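**Retrosynthetic overview**
1. The target (37) ⇐ nonapivalate 36 ⇐ seco-phenol 33: the last ring, the central 2,3-dihydrobenzofuran, is closed at its aryl–oxygen bond O1–C7a by an anodic dearomatisation / oxa-Michael / rearomatisation cascade.
2. Enabling feature: in the benzo ring of that dihydrobenzofuran (ring B) the C6 hydroxyl is para to C3a (the carbon carrying C3) and meta to C7a. Oxidising this one free phenol makes C7a an enone β-carbon five atoms from the C2 hydroxyl, while the other β-carbon, C4, is blocked by the oxolane.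
3. 33 ⇐ triaryl ketone 31 (transfer hydrogenation with dynamic kinetic resolution sets C2 and C3) ⇐ 4-acetylphenyl pivalate 29 + aryl bromides 16 and 27 (two ketone α-arylations).
4. 16 (oxolane): 1,4-diol cyclodehydration, with C3/C4 from an iridium-catalysed allylation of deoxybenzoin 3. 27 (outer dihydrobenzofuran): dirhodium carbene C–H insertion.
5. Ring order: oxolane (step 8) and outer dihydrobenzofuran (step 14) in separate branches, central dihydrobenzofuran last (step 22); the phenols travel as pivalates and are freed in the final step.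

Key step: step 22

Remark (assumption): the structure is taken exactly as the SMILES writes it, so the outer dihydrobenzofuran is joined to C3 of the central one through its C5 and carries its free hydroxyl at C7, next to the ring oxygen.
Conventions: TBS = tert-butyldimethylsilyl, Piv = pivaloyl, Bn = benzyl. Central dihydrobenzofuran locants: O1, C2, C3, C3a, C4–C7, C7a. Group X = (2R,3S,4R,5S)-4-[3,5-bis(pivaloyloxy)phenyl]-2,5-bis[4-(pivaloyloxy)phenyl]oxolan-3-yl. Group Y = (2R,3R)-3-[3,5-bis(pivaloyloxy)phenyl]-7-(pivaloyloxy)-2-[4-(pivaloyloxy)phenyl]-2,3-dihydro-1-benzofuran-5-yl.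

**Route**

Step 1
Reactants: 1 1-[4-(TBS-oxy)phenyl]ethan-1-one; 2 1-bromo-3,5-bis(TBS-oxy)benzene
Product: 3 2-[3,5-bis(TBS-oxy)phenyl]-1-[4-(TBS-oxy)phenyl]ethan-1-one
Conditions: Pd2(dba)3 (1.5 mol%), Xantphos (4 mol%), K3PO4, toluene, 80 °C
Reagents that add atoms: none
Why: Palladium-catalysed α-arylation of the methyl ketone enolate; the weak base K3PO4 spares the aryl silyl ethers and no stereocentre is formed.

Step 2
Reactants: 4 5-(benzyloxy)-2-bromobenzaldehyde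
Product: 5 ethyl (E)-3-[5-(benzyloxy)-2-bromophenyl]prop-2-enoate
Conditions: Ph3P=CHCO2Et, toluene, 80 °C
Reagents that add atoms: ethyl (triphenylphosphoranylidene)acetate, CCOC(=O)C=P(c1ccccc1)(c1ccccc1)c1ccccc1
Why: Wittig olefination with a stabilised ylide should give the (E)-cinnamate; no stereocentre.

Step 3
Reactants: 5 ethyl (E)-3-[5-(benzyloxy)-2-bromophenyl]prop-2-enoate
Product: 6 (E)-3-[5-(benzyloxy)-2-bromophenyl]prop-2-en-1-ol
Conditions: iBu2AlH (2.2 equiv), CH2Cl2, −78 °C; Rochelle salt work-up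
Reagents that add atoms: none
Why: 1,2-Reduction of the enoate by the aluminium hydride gives the allylic alcohol while the aryl bromide and benzyl ether are inert.

Step 4
Reactants: 6 (E)-3-[5-(benzyloxy)-2-bromophenyl]prop-2-en-1-ol
Product: 7 tert-butyl (E)-3-[5-(benzyloxy)-2-bromophenyl]prop-2-en-1-yl carbonate
Conditions: Boc2O, DMAP (10 mol%), CH2Cl2, 0 °C → rt
Reagents that add atoms: di-tert-butyl dicarbonate, CC(C)(C)OC(=O)OC(=O)OC(C)(C)C
Why: DMAP-catalysed O-acylation of the primary alcohol installs the carbonate leaving group for allylic substitution; the tert-butyl carbonate releases only the poorly nucleophilic tert-butoxide later.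

Step 5
Reactants: 3 2-[3,5-bis(TBS-oxy)phenyl]-1-[4-(TBS-oxy)phenyl]ethan-1-one; 7 tert-butyl (E)-3-[5-(benzyloxy)-2-bromophenyl]prop-2-en-1-yl carbonate
Product: 8 (2R,3S)-3-[5-(benzyloxy)-2-bromophenyl]-2-[3,5-bis(TBS-oxy)phenyl]-1-[4-(TBS-oxy)phenyl]pent-4-en-1-one
Conditions: LiN(SiMe3)2, THF, −78 °C; then [Ir(cod)Cl]2 (2 mol%), BINOL-derived N,N-bis[1-(2-methoxyphenyl)ethyl]phosphoramidite (4 mol%; the enantiomer that gives the 3S centre), 7, THF, 0 °C → rt
Reagents that add atoms: none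
Why: Iridium-catalysed asymmetric allylic alkylation of a prochiral ketone enolate: the chiral iridium π-allyl complex should set the allylic centre (C3) with branched regioselectivity, and the geometrically fixed (Z)-enolate should give the anti adduct, which places the two aryl groups cis on the later oxolane.

Step 6
Reactants: 8 (2R,3S)-pent-4-en-1-one from step 5
Product: 9 (2R,3S)-3-[5-(benzyloxy)-2-bromophenyl]-2-[3,5-bis(TBS-oxy)phenyl]-1-[4-(TBS-oxy)phenyl]pent-4-en-1-ol (both C1 epimers)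
Conditions: NaBH4, CeCl3·7H2O, MeOH/THF, −40 °C
Reagents that add atoms: none
Why: Luche reduction removes the ketone under nearly neutral conditions before the labile α-aryl centre can epimerise; the new carbinol centre need not be controlled because it is reset in step 8.

Step 7
Reactants: 9 (2R,3S)-pent-4-en-1-ol from step 6
Product: 10 (3S,4R)-3-[5-(benzyloxy)-2-bromophenyl]-4-[3,5-bis(TBS-oxy)phenyl]-5-[4-(TBS-oxy)phenyl]oxolan-2-ol (lactol, epimers at C2 and C5)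
Conditions: O3, CH2Cl2/MeOH, −78 °C, Sudan Red 7B as end-point indicator; then Me2S, −78 °C → rt
Reagents that add atoms: ozone, [O-][O+]=O
Why: Ozonolysis of the terminal alkene with reductive work-up; the aldehyde is trapped at once by the 1,4-hydroxyl as the lactol, which protects the α-aryl aldehyde from epimerisation.

Step 8
Reactants: 10 lactol from step 7; 11 (4-bromophenoxy)(tert-butyl)dimethylsilane
Product: 14 (2R,3S,4R,5S)-3-[5-(benzyloxy)-2-bromophenyl]-4-[3,5-bis(TBS-oxy)phenyl]-2,5-bis[4-(TBS-oxy)phenyl]oxolane, via aryl Grignard reagent 12 (not isolated), via seco-1,4-diol 13 (not isolated)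
Conditions: 11, Mg, THF, rt; then 10, THF, 0 °C → rt; aq. NH4Cl; then TsOH·H2O (5 mol%), CH2Cl2, 0 °C → rt
Reagents that add atoms: none
Why: Grignard addition to the lactol (as its hydroxy-aldehyde) followed by acid-catalysed cyclodehydration through a 4-silyloxybenzylic cation (SN1 etherification); both ether carbons should be set under thermodynamic control with each aryl trans to its ring neighbour, whatever the carbinol configurations, while C3 and C4 stay as set in step 5.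

Step 9
Reactants: 14 tetrakis-TBS oxolane from step 8
Product: 16 (2R,3S,4R,5S)-3-[5-(benzyloxy)-2-bromophenyl]-4-[3,5-bis(pivaloyloxy)phenyl]-2,5-bis[4-(pivaloyloxy)phenyl]oxolane, via tetraphenol 15 (not isolated)
Conditions: Bu4NF (4.2 equiv), THF, 0 °C; then PivCl (5 equiv), DMAP (cat.), 0 °C → rt
Reagents that add atoms: pivaloyl chloride, CC(C)(C)C(Cl)=O
Why: Fluoride cleavage of the four aryl silyl ethers and in-situ O-acylation of the phenoxides; the benzyl ether stays so ring B remains differentiated, and the electron-poor pivaloyloxyaryl groups make the benzylic ethers acid-stable from here on.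

Step 10
Reactants: 17 5-bromo-2-hydroxy-3-methoxybenzaldehyde; 18 4-methoxybenzyl chloride
Product: 19 5-bromo-3-methoxy-2-[(4-methoxybenzyl)oxy]benzaldehyde
Conditions: K2CO3, KI (cat.), DMF, 60 °C
Reagents that add atoms: none
Why: Williamson ether synthesis on the phenol; no stereocentre.

Step 11
Reactants: 19 aldehyde from step 10; 20 (3,5-dimethoxyphenyl)magnesium chloride
Product: 21 [5-bromo-3-methoxy-2-(4-methoxybenzyloxy)phenyl](3,5-dimethoxyphenyl)methanol (racemic)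
Conditions: THF, −78 → 0 °C; aq. NH4Cl
Reagents that add atoms: none
Why: Grignard addition to the aldehyde at low temperature leaves the aryl bromide untouched; the carbinol is oxidised next, so it is left racemic.

Step 12
Reactants: 21 diarylmethanol from step 11
Product: 22 [5-bromo-3-methoxy-2-(4-methoxybenzyloxy)phenyl](3,5-dimethoxyphenyl)methanone
Conditions: MnO2 (excess), CH2Cl2, rt
Reagents that add atoms: none
Why: MnO2 oxidation of the doubly benzylic alcohol to the benzophenone.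

Step 13
Reactants: 22 benzophenone from step 12
Product: 23 hydrazone of 22 (E/Z mixture)
Conditions: N2H4·H2O (10 equiv), AcOH (cat.), EtOH, reflux
Reagents that add atoms: hydrazine monohydrate, NN.O
Why: Condensation of the diaryl ketone with hydrazine to the hydrazone, the precursor of the diazo compound.

Step 14
Reactants: 23 hydrazone from step 13
Product: 25 (2S,3R)-5-bromo-3-(3,5-dimethoxyphenyl)-7-methoxy-2-(4-methoxyphenyl)-2,3-dihydro-1-benzofuran (cis), via diaryldiazomethane 24 (not isolated)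
Conditions: MnO2, CH2Cl2, 0 °C; then Rh2(R-PTAD)4 (1 mol%; or Rh2(S-PTAD)4, whichever gives the 3R centre), 0 °C → rt
Reagents that add atoms: none
Why: Oxidation to the diaryldiazomethane and dirhodium-catalysed intramolecular 1,5 C–H insertion of the donor/donor carbene into the benzylic ether C–H closes the outer dihydrobenzofuran; the chiral carboxylate catalyst should set C3 (3R) and give the cis ring.

Step 15
Reactants: 25 cis-dihydrobenzofuran from step 14
Product: 26 (2R,3R)-5-bromo-3-(3,5-dihydroxyphenyl)-2-(4-hydroxyphenyl)-2,3-dihydro-1-benzofuran-7-ol (trans)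
Conditions: BBr3 (8 equiv), CH2Cl2, −78 → 0 °C; MeOH, then H2O
Reagents that add atoms: none
Why: Lewis-acid O-demethylation of the four aryl methyl ethers; the same acid reversibly ionises the benzylic C2–O bond (4-oxygenated benzyl cation), which should reclose to the thermodynamically preferred 2,3-trans ring while C3, not involved, keeps its configuration.

Step 16
Reactants: 26 tetraphenol from step 15
Product: 27 (2R,3R)-5-bromo-3-[3,5-bis(pivaloyloxy)phenyl]-2-[4-(pivaloyloxy)phenyl]-2,3-dihydro-1-benzofuran-7-yl pivalate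
Conditions: PivCl (6 equiv), Et3N, DMAP (cat.), CH2Cl2, 0 °C → rt
Reagents that add atoms: pivaloyl chloride, CC(C)(C)C(Cl)=O
Why: Exhaustive O-acylation of the phenols; stereocentres untouched.

Step 17
Reactants: 28 1-(4-hydroxyphenyl)ethan-1-one
Product: 29 4-acetylphenyl pivalate
Conditions: PivCl, Et3N, DMAP (cat.), CH2Cl2, 0 °C → rt
Reagents that add atoms: pivaloyl chloride, CC(C)(C)C(Cl)=O
Why: O-acylation of the phenol; the ester deactivates this aryl ring so that the later benzylic C2–O bond is acid-stable.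

Step 18
Reactants: 29 4-acetylphenyl pivalate; 16 oxolane aryl bromide from step 9
Product: 30 4-{[4-(benzyloxy)-2-X-phenyl]acetyl}phenyl pivalate
Conditions: Pd2(dba)3 (2.5 mol%), Xantphos (6 mol%), K3PO4, toluene, 90 °C
Reagents that add atoms: none
Why: Palladium-catalysed ketone α-arylation joins the hindered aryl bromide to the least hindered (methyl ketone) enolate and forms the C3–C3a bond; K3PO4 should tolerate the aryl pivalates; no new stereocentre.

Step 19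
Reactants: 30 ketone from step 18; 27 benzofuranyl bromide from step 16
Product: 31 4-{[4-(benzyloxy)-2-X-phenyl](Y)acetyl}phenyl pivalate (equilibrating epimers at the new methine)
Conditions: Pd(OAc)2 (5 mol%), P(tBu)3·HBF4 (10 mol%), K3PO4, toluene, 100 °C
Reagents that add atoms: none
Why: Second palladium-catalysed α-arylation, now at the benzylic methylene; the new doubly benzylic α-keto methine is configurationally labile, which step 20 exploits.

Step 20
Reactants: 31 triaryl ketone from step 19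
Product: 32 4-{(1S,2S)-2-[4-(benzyloxy)-2-X-phenyl]-1-hydroxy-2-Y-ethyl}phenyl pivalate
Conditions: RuCl(p-cymene)[(S,S)-TsDPEN] (3 mol%), HCO2H/Et3N (1:1), DBU (0.3 equiv), DMF, 40 °C
Reagents that add atoms: none
Why: Noyori–Ikariya asymmetric transfer hydrogenation with dynamic kinetic resolution: base keeps the α-centre epimerising, the (S,S)-catalyst should deliver hydride to the carbonyl face that gives the 1S carbinol, and only the epimer whose Felkin–Anh conformer (bulky ortho-substituted ring B anti to hydride) exposes that face should react fast, giving the (1S,2S) alcohol that maps onto the trans ring.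

Step 21
Reactants: 32 benzyl ether from step 20
Product: 33 4-{(1S,2S)-1-hydroxy-2-(4-hydroxy-2-X-phenyl)-2-Y-ethyl}phenyl pivalate
Conditions: H2 (1 atm), 10% Pd/C, EtOAc, rt
Reagents that add atoms: none
Why: Hydrogenolysis of the unhindered aryl benzyl ether frees the ring B phenol; the ring-bound secondary benzylic C–O bonds are hindered and should be cleaved much more slowly.

Step 22
Reactants: 33 seco-phenol from step 21
Product: 36 4-[(2S,3S)-6-hydroxy-4-X-3-Y-2,3-dihydro-1-benzofuran-2-yl]phenyl pivalate, via quinol methyl ether 34 (not isolated), via cis-fused oxa-Michael adduct 35 (not isolated)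
Conditions: graphite anode, Pt cathode, undivided cell, LiClO4 (0.1 M), 2,6-lutidine, MeOH/CH2Cl2 (3:1), constant current, 2.2 F mol−1, 0 °C; then DBU (0.2 equiv), 0 °C; evaporate; CF3CO2H, CH2Cl2, 0 °C → rt
Reagents that add atoms: none
Why: Proposed new method: two-electron anodic oxidation of the only free phenol (C6–OH of ring B; every other oxygen is a pivalate or an alkyl aryl ether and should not be oxidised at this potential) gives a phenoxonium ion that methanol captures at C3a (para) to the 4-methoxycyclohexa-2,5-dienone 34, the classical anodic phenol-to-quinol-ether oxidation. In 34 C7a is an enone β-carbon, and base lets the C2 alkoxide add to it in a 5-exo-trig oxa-Michael closure to the cis-fused enone 35; the closest known reaction types are oxa-Michael cyclisations of 4-(2-hydroxyethyl)cyclohexadienones and the dearomatisation–Michael–rearomatisation meta-functionalisation of para-substituted phenols. Acid then enolises the ketone and ionises the allylic C3a–OMe bond, and loss of the C7a proton restores the arene, so the net result is a dehydrogenative C–H etherification meta to the phenol. One ring is closed (5-exo-trig at oxygen); C3a and C7a are only transient stereocentres, and C2 and C3 keep their configuration because no bond to them is made or broken. Regioselectivity is secured because the other β-carbon, C4, carries the oxolane, so an adduct there cannot aromatise and reverts, and loss of the C3 proton to a quinone methide is disfavoured because allylic strain against the C4 substituent holds the C3–H bond in the ring plane. The current is switched off before acid is added, so the electron-rich product phenol never meets the anode.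

Step 23
Reactants: 36 nonapivalate from step 22
Product: 37 target
Conditions: NaOMe (12 equiv), degassed MeOH/THF, 0 °C → rt, argon; then AcOH to pH 6
Reagents that add atoms: none
Why: Methoxide transesterification removes all nine aryl pivalates under non-acidic conditions, so the acid-labile 4-hydroxybenzylic ether centres should not epimerise.

**Compound list**
1 | 1-[4-(tert-butyldimethylsilyloxy)phenyl]ethan-1-one | CC(=O)c1ccc(O[Si](C)(C)C(C)(C)C)cc1 | starting material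
2 | 1-bromo-3,5-bis(tert-butyldimethylsilyloxy)benzene | Brc1cc(O[Si](C)(C)C(C)(C)C)cc(O[Si](C)(C)C(C)(C)C)c1 | starting material
3 | 2-[3,5-bis(TBS-oxy)phenyl]-1-[4-(TBS-oxy)phenyl]ethan-1-one | O=C(Cc1cc(O[Si](C)(C)C(C)(C)C)cc(O[Si](C)(C)C(C)(C)C)c1)c1ccc(O[Si](C)(C)C(C)(C)C)cc1 | intermediate
4 | 5-(benzyloxy)-2-bromobenzaldehyde | O=Cc1cc(OCc2ccccc2)ccc1Br | starting material
5 | ethyl (E)-3-[5-(benzyloxy)-2-bromophenyl]prop-2-enoate | CCOC(=O)/C=C/c1cc(OCc2ccccc2)ccc1Br | intermediate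
6 | (E)-3-[5-(benzyloxy)-2-bromophenyl]prop-2-en-1-ol | OC/C=C/c1cc(OCc2ccccc2)ccc1Br | intermediate
7 | tert-butyl (E)-3-[5-(benzyloxy)-2-bromophenyl]prop-2-en-1-yl carbonate | CC(C)(C)OC(=O)OC/C=C/c1cc(OCc2ccccc2)ccc1Br | intermediate
8 | (2R,3S)-3-[5-(benzyloxy)-2-bromophenyl]-2-[3,5-bis(TBS-oxy)phenyl]-1-[4-(TBS-oxy)phenyl]pent-4-en-1-one | C=C[C@H](c1cc(OCc2ccccc2)ccc1Br)[C@H](c1cc(O[Si](C)(C)C(C)(C)C)cc(O[Si](C)(C)C(C)(C)C)c1)C(=O)c1ccc(O[Si](C)(C)C(C)(C)C)cc1 | intermediate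
9 | (2R,3S)-3-[5-(benzyloxy)-2-bromophenyl]-2-[3,5-bis(TBS-oxy)phenyl]-1-[4-(TBS-oxy)phenyl]pent-4-en-1-ol (C1 epimers) | C=C[C@H](c1cc(OCc2ccccc2)ccc1Br)[C@H](c1cc(O[Si](C)(C)C(C)(C)C)cc(O[Si](C)(C)C(C)(C)C)c1)C(O)c1ccc(O[Si](C)(C)C(C)(C)C)cc1 | intermediate
10 | (3S,4R)-3-[5-(benzyloxy)-2-bromophenyl]-4-[3,5-bis(TBS-oxy)phenyl]-5-[4-(TBS-oxy)phenyl]oxolan-2-ol (epimers at C2 and C5) | OC1[C@H](c2cc(OCc3ccccc3)ccc2Br)[C@H](c2cc(O[Si](C)(C)C(C)(C)C)cc(O[Si](C)(C)C(C)(C)C)c2)C(c2ccc(O[Si](C)(C)C(C)(C)C)cc2)O1 | intermediate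
11 | (4-bromophenoxy)(tert-butyl)dimethylsilane | Brc1ccc(O[Si](C)(C)C(C)(C)C)cc1 | starting material
12 | [4-(tert-butyldimethylsilyloxy)phenyl]magnesium bromide | Br[Mg]c1ccc(O[Si](C)(C)C(C)(C)C)cc1 | intermediate
13 | (2S,3R)-2-[5-(benzyloxy)-2-bromophenyl]-3-[3,5-bis(TBS-oxy)phenyl]-1,4-bis[4-(TBS-oxy)phenyl]butane-1,4-diol (carbinol epimers) | OC(c1ccc(O[Si](C)(C)C(C)(C)C)cc1)[C@H](c1cc(OCc2ccccc2)ccc1Br)[C@H](c1cc(O[Si](C)(C)C(C)(C)C)cc(O[Si](C)(C)C(C)(C)C)c1)C(O)c1ccc(O[Si](C)(C)C(C)(C)C)cc1 | intermediate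
14 | (2R,3S,4R,5S)-3-[5-(benzyloxy)-2-bromophenyl]-4-[3,5-bis(TBS-oxy)phenyl]-2,5-bis[4-(TBS-oxy)phenyl]oxolane | Brc1c(cc(OCc2ccccc2)cc1)[C@@H]1[C@H](c2cc(O[Si](C)(C)C(C)(C)C)cc(O[Si](C)(C)C(C)(C)C)c2)[C@@H](c2ccc(O[Si](C)(C)C(C)(C)C)cc2)O[C@H]1c1ccc(O[Si](C)(C)C(C)(C)C)cc1 | intermediate
15 | (2R,3S,4R,5S)-3-[5-(benzyloxy)-2-bromophenyl]-4-(3,5-dihydroxyphenyl)-2,5-bis(4-hydroxyphenyl)oxolane | Brc1c(cc(OCc2ccccc2)cc1)[C@@H]1[C@H](c2cc(O)cc(O)c2)[C@@H](c2ccc(O)cc2)O[C@H]1c1ccc(O)cc1 | intermediate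
16 | (2R,3S,4R,5S)-3-[5-(benzyloxy)-2-bromophenyl]-4-[3,5-bis(pivaloyloxy)phenyl]-2,5-bis[4-(pivaloyloxy)phenyl]oxolane | Brc1c(cc(OCc2ccccc2)cc1)[C@@H]1[C@H](c2cc(OC(=O)C(C)(C)C)cc(OC(=O)C(C)(C)C)c2)[C@@H](c2ccc(OC(=O)C(C)(C)C)cc2)O[C@H]1c1ccc(OC(=O)C(C)(C)C)cc1 | intermediate
17 | 5-bromo-2-hydroxy-3-methoxybenzaldehyde | O=Cc1cc(Br)cc(OC)c1O | starting material
18 | 4-methoxybenzyl chloride | COc1ccc(CCl)cc1 | starting material
19 | 5-bromo-3-methoxy-2-[(4-methoxybenzyl)oxy]benzaldehyde | O=Cc1cc(Br)cc(OC)c1OCc1ccc(OC)cc1 | intermediate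
20 | (3,5-dimethoxyphenyl)magnesium chloride | Cl[Mg]c1cc(OC)cc(OC)c1 | starting material
21 | [5-bromo-3-methoxy-2-(4-methoxybenzyloxy)phenyl](3,5-dimethoxyphenyl)methanol (racemic) | OC(c1cc(OC)cc(OC)c1)c1cc(Br)cc(OC)c1OCc1ccc(OC)cc1 | intermediate
22 | [5-bromo-3-methoxy-2-(4-methoxybenzyloxy)phenyl](3,5-dimethoxyphenyl)methanone | O=C(c1cc(OC)cc(OC)c1)c1cc(Br)cc(OC)c1OCc1ccc(OC)cc1 | intermediate
23 | hydrazone of 22 (E/Z mixture) | NN=C(c1cc(OC)cc(OC)c1)c1cc(Br)cc(OC)c1OCc1ccc(OC)cc1 | intermediate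
24 | [5-bromo-3-methoxy-2-(4-methoxybenzyloxy)phenyl](3,5-dimethoxyphenyl)diazomethane | [N-]=[N+]=C(c1cc(OC)cc(OC)c1)c1cc(Br)cc(OC)c1OCc1ccc(OC)cc1 | intermediate
25 | (2S,3R)-5-bromo-3-(3,5-dimethoxyphenyl)-7-methoxy-2-(4-methoxyphenyl)-2,3-dihydro-1-benzofuran (cis) | Brc1cc(OC)c2c(c1)[C@@H](c1cc(OC)cc(OC)c1)[C@@H](c1ccc(OC)cc1)O2 | intermediate
26 | (2R,3R)-5-bromo-3-(3,5-dihydroxyphenyl)-2-(4-hydroxyphenyl)-2,3-dihydro-1-benzofuran-7-ol (trans) | Brc1cc(O)c2c(c1)[C@@H](c1cc(O)cc(O)c1)[C@H](c1ccc(O)cc1)O2 | intermediate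
27 | (2R,3R)-5-bromo-3-[3,5-bis(pivaloyloxy)phenyl]-2-[4-(pivaloyloxy)phenyl]-2,3-dihydro-1-benzofuran-7-yl pivalate | Brc1cc(OC(=O)C(C)(C)C)c2c(c1)[C@@H](c1cc(OC(=O)C(C)(C)C)cc(OC(=O)C(C)(C)C)c1)[C@H](c1ccc(OC(=O)C(C)(C)C)cc1)O2 | intermediate
28 | 1-(4-hydroxyphenyl)ethan-1-one | CC(=O)c1ccc(O)cc1 | starting material
29 | 4-acetylphenyl pivalate | CC(=O)c1ccc(OC(=O)C(C)(C)C)cc1 | intermediate
30 | 4-{[4-(benzyloxy)-2-X-phenyl]acetyl}phenyl pivalate | CC(C)(C)C(=O)Oc1ccc(cc1)C(=O)Cc1c(cc(OCc2ccccc2)cc1)[C@@H]1[C@H](c2cc(OC(=O)C(C)(C)C)cc(OC(=O)C(C)(C)C)c2)[C@@H](c2ccc(OC(=O)C(C)(C)C)cc2)O[C@H]1c1ccc(OC(=O)C(C)(C)C)cc1 | intermediate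
31 | 4-{[4-(benzyloxy)-2-X-phenyl](Y)acetyl}phenyl pivalate (epimers at the methine) | CC(C)(C)C(=O)Oc1ccc(cc1)C(=O)C(c1c(cc(OCc2ccccc2)cc1)[C@@H]1[C@H](c2cc(OC(=O)C(C)(C)C)cc(OC(=O)C(C)(C)C)c2)[C@@H](c2ccc(OC(=O)C(C)(C)C)cc2)O[C@H]1c1ccc(OC(=O)C(C)(C)C)cc1)c1cc(OC(=O)C(C)(C)C)c2c(c1)[C@@H](c1cc(OC(=O)C(C)(C)C)cc(OC(=O)C(C)(C)C)c1)[C@H](c1ccc(OC(=O)C(C)(C)C)cc1)O2 | intermediate
32 | 4-{(1S,2S)-2-[4-(benzyloxy)-2-X-phenyl]-1-hydroxy-2-Y-ethyl}phenyl pivalate | CC(C)(C)C(=O)Oc1ccc(cc1)[C@@H](O)[C@H](c1c(cc(OCc2ccccc2)cc1)[C@@H]1[C@H](c2cc(OC(=O)C(C)(C)C)cc(OC(=O)C(C)(C)C)c2)[C@@H](c2ccc(OC(=O)C(C)(C)C)cc2)O[C@H]1c1ccc(OC(=O)C(C)(C)C)cc1)c1cc(OC(=O)C(C)(C)C)c2c(c1)[C@@H](c1cc(OC(=O)C(C)(C)C)cc(OC(=O)C(C)(C)C)c1)[C@H](c1ccc(OC(=O)C(C)(C)C)cc1)O2 | intermediate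
33 | 4-{(1S,2S)-1-hydroxy-2-(4-hydroxy-2-X-phenyl)-2-Y-ethyl}phenyl pivalate | CC(C)(C)C(=O)Oc1ccc(cc1)[C@@H](O)[C@H](c1c(cc(O)cc1)[C@@H]1[C@H](c2cc(OC(=O)C(C)(C)C)cc(OC(=O)C(C)(C)C)c2)[C@@H](c2ccc(OC(=O)C(C)(C)C)cc2)O[C@H]1c1ccc(OC(=O)C(C)(C)C)cc1)c1cc(OC(=O)C(C)(C)C)c2c(c1)[C@@H](c1cc(OC(=O)C(C)(C)C)cc(OC(=O)C(C)(C)C)c1)[C@H](c1ccc(OC(=O)C(C)(C)C)cc1)O2 | intermediate
34 | quinol methyl ether of 33: ring B as 1-methoxy-4-oxo-2-X-cyclohexa-2,5-dien-1-yl, carbinol and methine centres as in 33, C3a unassigned | CC(C)(C)C(=O)Oc1ccc(cc1)[C@@H](O)[C@H](C1(OC)C=CC(=O)C=C1[C@@H]1[C@H](c2cc(OC(=O)C(C)(C)C)cc(OC(=O)C(C)(C)C)c2)[C@@H](c2ccc(OC(=O)C(C)(C)C)cc2)O[C@H]1c1ccc(OC(=O)C(C)(C)C)cc1)c1cc(OC(=O)C(C)(C)C)c2c(c1)[C@@H](c1cc(OC(=O)C(C)(C)C)cc(OC(=O)C(C)(C)C)c1)[C@H](c1ccc(OC(=O)C(C)(C)C)cc1)O2 | intermediate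
35 | 4-(3a-methoxy-6-oxo-4-X-3-Y-2,3,3a,6,7,7a-hexahydro-1-benzofuran-2-yl)phenyl pivalate, cis ring fusion, C2 and C3 as in 33 | CC(C)(C)C(=O)Oc1ccc(cc1)[C@H]1OC2CC(=O)C=C([C@@H]3[C@H](c4cc(OC(=O)C(C)(C)C)cc(OC(=O)C(C)(C)C)c4)[C@@H](c4ccc(OC(=O)C(C)(C)C)cc4)O[C@H]3c3ccc(OC(=O)C(C)(C)C)cc3)C2(OC)[C@@H]1c1cc(OC(=O)C(C)(C)C)c2c(c1)[C@@H](c1cc(OC(=O)C(C)(C)C)cc(OC(=O)C(C)(C)C)c1)[C@H](c1ccc(OC(=O)C(C)(C)C)cc1)O2 | intermediate
36 | 4-[(2S,3S)-6-hydroxy-4-X-3-Y-2,3-dihydro-1-benzofuran-2-yl]phenyl pivalate (nonapivalate, central 6-OH free) | CC(C)(C)C(=O)Oc1ccc(cc1)[C@H]1Oc2cc(O)cc([C@@H]3[C@H](c4cc(OC(=O)C(C)(C)C)cc(OC(=O)C(C)(C)C)c4)[C@@H](c4ccc(OC(=O)C(C)(C)C)cc4)O[C@H]3c3ccc(OC(=O)C(C)(C)C)cc3)c2[C@@H]1c1cc(OC(=O)C(C)(C)C)c2c(c1)[C@@H](c1cc(OC(=O)C(C)(C)C)cc(OC(=O)C(C)(C)C)c1)[C@H](c1ccc(OC(=O)C(C)(C)C)cc1)O2 | intermediate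
37 | target | Oc1ccc([C@H]2Oc3cc(O)cc([C@@H]4[C@H](c5cc(O)cc(O)c5)[C@@H](c5ccc(O)cc5)O[C@H]4c4ccc(O)cc4)c3[C@@H]2c2cc(O)c3c(c2)[C@@H](c2cc(O)cc(O)c2)[C@H](c2ccc(O)cc2)O3)cc1 | target

**Step count and risks**
Total steps: 23. Longest linear sequence: 14 steps (steps 2–9, then 18–23).

Steps most likely to fail:

1. Step 22 (proposed new method). What may go wrong: after oxidation the dienone may lose the C3 substituent as a stabilised benzylic cation (ipso-dealkylation) or lose the C3 proton to a quinone methide before the ring closes; methanol may also add to C7a in competition with the tethered alkoxide, and over-oxidation at the anode is possible. Fallback, from 33 back to 36, in three isolated stages of known chemistry with a stoichiometric trivalent iodine oxidant instead of electrolysis: oxidation of 33 with PhI(OAc)2 in MeCN/H2O at 0 °C to the para-quinol F1; base-mediated (DBU, CH2Cl2) intramolecular oxa-Michael addition to the cis-fused 3a-hydroxy enone F2, which can be purified; then dehydrative rearomatisation (CF3CO2H in CH2Cl2, or SOCl2/pyridine) to 36.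

2. Step 20. What may go wrong: epimerisation of the congested α-methine may be slower than reduction, so no dynamic resolution takes place, or hydride transfer to the hindered ketone may stall. Fallback, from 31 back to 32, by substrate control and recycling instead of catalyst control: reduction with LiBH(sBu)3 in THF at −78 °C (Felkin–Anh addition, no epimerisation) should give 32 together with its (1R,2R)-diastereomer F3; the two are diastereomers and are separated by chromatography; F3 is re-oxidised with Dess–Martin periodinane to 31, re-equilibrated with DBU and recycled.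

3. Step 19. What may go wrong: reductive elimination at the congested benzylic carbon may be slow, so that protodebromination of 27 or O-arylation of the enolate takes over. Fallback, from 30 and 27 back to 31, with the polarity of the coupling reversed: α-bromination of 30 with CuBr2 (EtOAc/CHCl3, reflux) to the α-bromo ketone F4; Miyaura borylation of 27 (B2pin2, Pd(dppf)Cl2, KOAc, dioxane, 80 °C) to the pinacol boronate F5; Suzuki–Miyaura coupling of F4 with F5 (Pd(OAc)2, P(o-tolyl)3, K3PO4, toluene/H2O, 60 °C) to 31.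

Further compounds
F1 | step 22 | para-quinol of 33 (ring B as 1-hydroxy-4-oxo-2-X-cyclohexa-2,5-dien-1-yl) | CC(C)(C)C(=O)Oc1ccc(cc1)[C@@H](O)[C@H](C1(O)C=CC(=O)C=C1[C@@H]1[C@H](c2cc(OC(=O)C(C)(C)C)cc(OC(=O)C(C)(C)C)c2)[C@@H](c2ccc(OC(=O)C(C)(C)C)cc2)O[C@H]1c1ccc(OC(=O)C(C)(C)C)cc1)c1cc(OC(=O)C(C)(C)C)c2c(c1)[C@@H](c1cc(OC(=O)C(C)(C)C)cc(OC(=O)C(C)(C)C)c1)[C@H](c1ccc(OC(=O)C(C)(C)C)cc1)O2
F2 | step 22 | 4-(3a-hydroxy-6-oxo-4-X-3-Y-2,3,3a,6,7,7a-hexahydro-1-benzofuran-2-yl)phenyl pivalate, cis ring fusion | CC(C)(C)C(=O)Oc1ccc(cc1)[C@H]1OC2CC(=O)C=C([C@@H]3[C@H](c4cc(OC(=O)C(C)(C)C)cc(OC(=O)C(C)(C)C)c4)[C@@H](c4ccc(OC(=O)C(C)(C)C)cc4)O[C@H]3c3ccc(OC(=O)C(C)(C)C)cc3)C2(O)[C@@H]1c1cc(OC(=O)C(C)(C)C)c2c(c1)[C@@H](c1cc(OC(=O)C(C)(C)C)cc(OC(=O)C(C)(C)C)c1)[C@H](c1ccc(OC(=O)C(C)(C)C)cc1)O2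
F3 | step 20 | 4-{(1R,2R)-2-[4-(benzyloxy)-2-X-phenyl]-1-hydroxy-2-Y-ethyl}phenyl pivalate | CC(C)(C)C(=O)Oc1ccc(cc1)[C@H](O)[C@@H](c1c(cc(OCc2ccccc2)cc1)[C@@H]1[C@H](c2cc(OC(=O)C(C)(C)C)cc(OC(=O)C(C)(C)C)c2)[C@@H](c2ccc(OC(=O)C(C)(C)C)cc2)O[C@H]1c1ccc(OC(=O)C(C)(C)C)cc1)c1cc(OC(=O)C(C)(C)C)c2c(c1)[C@@H](c1cc(OC(=O)C(C)(C)C)cc(OC(=O)C(C)(C)C)c1)[C@H](c1ccc(OC(=O)C(C)(C)C)cc1)O2
F4 | step 19 | 4-{bromo[4-(benzyloxy)-2-X-phenyl]acetyl}phenyl pivalate | CC(C)(C)C(=O)Oc1ccc(cc1)C(=O)C(Br)c1c(cc(OCc2ccccc2)cc1)[C@@H]1[C@H](c2cc(OC(=O)C(C)(C)C)cc(OC(=O)C(C)(C)C)c2)[C@@H](c2ccc(OC(=O)C(C)(C)C)cc2)O[C@H]1c1ccc(OC(=O)C(C)(C)C)cc1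
F5 | step 19 | 2-Y-4,4,5,5-tetramethyl-1,3,2-dioxaborolane (pinacol boronate of 27) | CC1(C)OB(OC1(C)C)c1cc(OC(=O)C(C)(C)C)c2c(c1)[C@@H](c1cc(OC(=O)C(C)(C)C)cc(OC(=O)C(C)(C)C)c1)[C@H](c1ccc(OC(=O)C(C)(C)C)cc1)O2
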